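## Structural features

The target is a monocyclic 1,2-dioxane, counted here as O1, O2, C3, C4, C5, C6. C3 is a methoxy peroxyketal carbon that also carries an unbranched sixteen-carbon chain with a 4-yne and a (6E)-ene; C6 is a CH that carries a CH2CO2H arm. The two stereocentres, C3 (R) and C6 (S), face each other 1,4 across the ring with only the C4 and C5 methylenes between them. The methoxy group and the acid arm are cis, which in the chair puts OMe axial (anomeric to O2) and both carbon substituents equatorial, so C3 is the thermodynamically preferred epimer relative to C6. Fragile groups are the O–O bond (reducing agents, phosphines, low-valent metals, and base, because C6–H is alpha to O1 and C6–O1 is beta to the carboxyl group), the peroxyketal (ionises and exchanges under acid) and the conjugated enyne (hydrogenation, hydrometalation, electrophilic oxidants). The real difficulty is to close a six-membered peroxide through two C–O bonds and to fix the absolute configuration at C6, which has no neighbouring stereocentre to lean on. The key step exploits the unbranched six-carbon run C3, C4, C5, C6, acid CH2, carboxyl carbon: bonding the carboxyl carbon back to C3 gives a carbocycle in which C3 and C6 are the termini of a cyclohexa-1,3-diene, and the carboxyl carbon, as the inner oxygen-bearing diene carbon, already holds one of its oxygens.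

## Logic of the disconnections

16 from 15. No bond is cut; the single enantiomer is traced back to its racemate. The ring-forming step uses a flat achiral diene, and no handle near C6 allows an earlier separation. The gain is that every earlier intermediate may be racemic. The demand is an enantiomer separation at the end that does not exchange the peroxyketal.

15 from 14. The C3–OMe bond is cut and C3 is joined instead to a carboxyl oxygen, so that the acid arm and the ketal carbon are tied as a bridging lactone. This removes the need to control C3 separately and hides the free acid. The forward opening must proceed by alkyl–oxygen cleavage, must not esterify the acid, and must run under equilibrating conditions so that C3 settles correctly.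

14 from 13. The ring oxygen between C3 and the carbonyl carbon is deleted, which turns the C3–O bond into a C3–C bond. All six carbons of the run now sit in one carbocycle bridging the dioxane. The forward oxygen insertion must select C3 over the CH2 group as migrating carbon, spare the enyne and leave the O–O bond intact.

13 from 12. No skeletal bond is cut; the bridging carbonyl is rewritten as its silyl enol ether. This exposes the ring alkene that a [4+2] transform needs. The forward unmasking must avoid base.

12 from 11. The C3–O2 and C6–O1 bonds are cut and dioxygen is released. The peroxide ring, both stereocentres and both C–O bonds disappear in one transform, leaving an achiral diene. The forward step must favour cycloaddition over ene-type oxygenation and must not touch the enyne.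

11 from 9. The O–Si bond is cut, by way of 10. The demand is regioselective kinetic removal of the hydrogen on the chain-bearing carbon and not of a gamma hydrogen.

9 from 7 and 6. The C–C bond between the future C3 and the first chain carbon is cut. The ring comes from a commodity enone and the whole side chain from one electrophile. The forward alkylation must use the kinetic cross-conjugated dienolate before it equilibrates.

6 from 5. The C–I bond is exchanged for C–OH; the demand is only that the enyne is not attacked.

5 from 3 and 4. The bond between the alkyne carbon and the alkene carbon is cut, giving two simple fragments. The coupling must retain the E geometry.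

3 from 1. The C–I bond and the C–H bond on the neighbouring carbon are removed to return to a terminal alkyne. The forward hydrometalation must be syn and terminal-selective.

## Other disconnections considered

Alternative 1: The cut is the C4–C5 bond, taken at the alkene level, which opens the ring to the acyclic mixed peroxyketal A2 carrying a vinyl group on each of C3 and C6. In the forward direction a ruthenium alkylidene such as the second-generation Grubbs catalyst would close A2 to the 3,6-dihydro-1,2-dioxine A1 with loss of the two terminal CH2 groups.
- In its favour: ring-closing metathesis tolerates dialkyl peroxides and is a known route to six-membered cyclic peroxides. C6 can be introduced as one enantiomer from an enantiopure allylic alcohol derivative, so no resolution is needed. On absolute stereocontrol this alternative is better than the chosen plan.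
- Against it here: the enyne cannot be present during metathesis, so the alkyne must be silyl-capped as in A1 and the (E)-alkene added later by coupling with 3. The new C4=C5 bond must then be saturated without touching O–O or the alkyne, which leaves little beyond diimide. A2 itself requires O-alkylation of a tertiary methoxy hydroperoxide by a secondary allylic electrophile, where SN2' attack and elimination compete.
- Comparison: C3 would have to be equilibrated in acidic methanol after ring closure, as in the chosen plan, so the two are equal there. The metathesis is better precedented on peroxides than the oxygen insertion of the chosen plan. The chosen plan forms both C–O bonds in one step, carries the complete chain throughout, and should be shorter, since A1 still needs reduction, desilylation, coupling and saponification.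

Alternative 2: The cut is the O2–C3 bond. In the forward direction acid would convert the dimethyl ketal of the hydroperoxide A4 into an oxocarbenium ion, which the C6 hydroperoxide captures in a six-membered closure to give A3.
- In its favour: this is the best-precedented way to a 3-methoxy-1,2-dioxane. C6 would come from an enantiopure secondary alcohol with inversion when the peroxide is introduced, so the absolute configuration is made and not separated, which is better than the chosen plan. C3 is set by the same anomeric preference (equal), and the full enyne chain can be present throughout (equal).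
- Against it here: displacement at a secondary carbon by a peroxide nucleophile suffers from elimination and possible erosion of configuration. The hydroperoxide must survive several operations. After ring closure the silyl ether of A3 must still be cleaved and the primary alcohol oxidised in two stages to the acid next to a peroxide.
- Comparison: on structure and mechanism this alternative is the sounder plan, because every step is of a known type. The chosen plan is ahead only in step economy (ten steps against a sequence likely to be about half as long again) and in making two C–O bonds at once; it pays with a resolution and one untested step.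

Alternative 3: The cuts are the O1–C6 bond and the CH2–CO2 bond. In the forward direction the unsaturated hydroperoxy ketal A6 would be treated with a divalent palladium catalyst bearing a chiral ligand, under carbon monoxide in methanol with a reoxidant. 6-exo oxypalladation, CO insertion and methanolysis would give A5.
- In its favour: the ring, the C6 stereocentre and the ester arm arise in one catalytic step from a precursor that is a few steps from a simple ketone. Enantiocontrol would be catalytic, with no loss of half the material, which on paper is better than the chosen plan. The step count would be equal or slightly lower.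
- Against it here: hydroperoxides are prone to redox decomposition by palladium and by reoxidants such as CuCl2, and carbon monoxide with palladium hydrides can reduce O–O. Enantioselective oxypalladation by a peroxide oxygen with carbonylative trapping is undemonstrated, which makes two untested features against one in the chosen plan. The alkyne must be capped and the enyne completed afterwards with 3.
- Comparison: A6 is racemic at C3, so A5 would form with its C3 epimer and need acid equilibration, equal to the chosen plan. The chosen plan is mechanistically more secure; this alternative would be superior only if the catalysis could be made to work.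

Key step: step 6

Remark: 12 to 15 are racemates, each written with the SMILES of the enantiomer that is carried on to 16. The discussion counts the ring O1, O2, C3 (ketal carbon), C4, C5, C6 (CH), whereas the systematic names give the CH carbon locant 3 and the ketal carbon locant 6.

## Route

Step 1
Reactants: 1 undec-1-yne
Product: 3 (E)-1-iodoundec-1-ene, via diisobutyl[(E)-undec-1-enyl]alane 2 (not isolated)
Conditions: iBu2AlH, hexane, 50 °C; then I2, THF, −50 °C to rt
Reagents that add atoms: iodine, SMILES II
Why: Syn hydroalumination of the terminal alkyne places aluminium on C1 and hydrogen on C2, and iodinolysis of the alkenyl–aluminium bond occurs with retention, so only the (E)-iodide should form (hydroalumination–iodination).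

Step 2
Reactants: 3 (E)-1-iodoundec-1-ene; 4 pent-4-yn-1-ol
Product: 5 (E)-hexadec-6-en-4-yn-1-ol
Conditions: Pd(PPh3)2Cl2 (2 mol %), CuI (4 mol %), Et3N, THF, rt
Reagents that add atoms: none
Why: Sonogashira coupling: oxidative addition of the alkenyl iodide to zerovalent palladium formed in situ, transmetalation from the copper acetylide and reductive elimination join the sp and sp2 carbons with retention of the E geometry; the free hydroxyl group is tolerated.

Step 3
Reactants: 5 (E)-hexadec-6-en-4-yn-1-ol
Product: 6 (E)-1-iodohexadec-6-en-4-yne
Conditions: PPh3, I2, imidazole, CH2Cl2, 0 °C to rt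
Reagents that add atoms: iodine, SMILES II
Why: Appel reaction: the alcohol is activated as an alkoxyphosphonium ion and displaced by iodide at the primary carbon; the enyne is inert to these conditions.

Step 4
Reactants: 7 cyclohex-2-en-1-one; 6 (E)-1-iodohexadec-6-en-4-yne
Product: 9 rac-6-[(6E)-hexadec-6-en-4-yn-1-yl]cyclohex-2-en-1-one, via lithium cyclohexa-1,5-dien-1-olate 8 (not isolated)
Conditions: LiN(iPr)2, THF, −78 °C; then 6, DMPU, −78 to −20 °C
Reagents that add atoms: none
Why: The hindered amide removes an alpha-prime hydrogen of 7 under kinetic control to give the cross-conjugated dienolate, which is C-alkylated by the primary iodide with DMPU as promoter (kinetic enolate alkylation); the enolate is kept in slight excess to limit dialkylation, and the new stereocentre forms racemic and is flattened again in step 5.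

Step 5
Reactants: 9 rac-6-[(6E)-hexadec-6-en-4-yn-1-yl]cyclohex-2-en-1-one
Product: 11 tert-butyl({2-[(6E)-hexadec-6-en-4-yn-1-yl]cyclohexa-1,5-dien-1-yl}oxy)dimethylsilane, via lithium 2-alkylcyclohexa-1,5-dien-1-olate 10 (not isolated)
Conditions: LiN(iPr)2, THF, −78 °C; then TBSCl, DMPU, −78 to 0 °C
Reagents that add atoms: tert-butyldimethylsilyl chloride, SMILES CC(C)(C)[Si](C)(C)Cl
Why: A second kinetic deprotonation removes the remaining alpha-prime hydrogen in preference to a gamma hydrogen, and O-silylation of the cross-conjugated dienolate (silyl enol ether formation) fixes the 1-alkyl-2-silyloxy-1,3-diene. The tert-butyldimethylsilyl group is chosen because it survives a neutral work-up and is slow to migrate to oxygen in step 6, yet is still removable by fluoride.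

Step 6
Reactants: 11 tert-butyl({2-[(6E)-hexadec-6-en-4-yn-1-yl]cyclohexa-1,5-dien-1-yl}oxy)dimethylsilane
Product: 12 rac-tert-butyl({(1R,4S)-1-[(6E)-hexadec-6-en-4-yn-1-yl]-2,3-dioxabicyclo[2.2.2]oct-5-en-6-yl}oxy)dimethylsilane
Conditions: O2 (gas), 5,10,15,20-tetraphenylporphyrin (0.5 mol %), visible light, CH2Cl2, −78 °C
Reagents that add atoms: dioxygen, SMILES O=O
Why: Energy transfer from the excited porphyrin gives singlet oxygen, which adds as the two-atom partner across the diene termini C3 and C6 in a concerted, asynchronous [4+2] cycloaddition, bonding being more advanced at C3, the nucleophilic carbon of the enol ether. The closest known reaction type is the ascaridole-type endoperoxidation of cyclohexa-1,3-dienes, which extends to 2-silyloxy dienes. The 1,2-dioxane closes in a pericyclic Diels–Alder mode, suprafacial on both partners, as part of a 2,3-dioxabicyclo[2.2.2]octene. C3 and C6 become stereocentres together; their relative configuration is fixed by the suprafacial addition and the bicyclic frame, while the two faces of the flat achiral diene are enantiotopic, so 12 should form as a racemate. The step needs periselectivity (cycloaddition over ene reaction, [2+2] addition and silyl transfer to oxygen) and chemoselectivity (diene over enyne). The ring-locked s-cis geometry and the electron-rich diene favour the cycloaddition, the bulky silyl group and the low temperature hold back the silyl shift and the ene pathway, and a 1,2-disubstituted alkene conjugated to an alkyne is a poor partner for electrophilic singlet oxygen. The triplet energy of the sensitiser is far too low to isomerise the (E)-enyne.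

Step 7
Reactants: 12 rac-tert-butyl({(1R,4S)-1-[(6E)-hexadec-6-en-4-yn-1-yl]-2,3-dioxabicyclo[2.2.2]oct-5-en-6-yl}oxy)dimethylsilane
Product: 13 rac-(1S,4R)-4-[(6E)-hexadec-6-en-4-yn-1-yl]-2,3-dioxabicyclo[2.2.2]octan-5-one
Conditions: 48% aq. HF, MeCN, 0 °C; NaH2PO4/Na2HPO4 buffer (pH 7) work-up
Reagents that add atoms: none
Why: Fluoride-assisted protodesilylation of the silyl enol ether under acidic conditions unveils the ketone without any base that could start Kornblum–DeLaMare rearrangement at C6–H or beta-elimination of the peroxide; neither stereocentre is touched.

Step 8
Reactants: 13 rac-(1S,4R)-4-[(6E)-hexadec-6-en-4-yn-1-yl]-2,3-dioxabicyclo[2.2.2]octan-5-one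
Product: 14 rac-(1R,5S)-1-[(6E)-hexadec-6-en-4-yn-1-yl]-2,6,7-trioxabicyclo[3.2.2]nonan-3-one
Conditions: mCPBA, CH2Cl2, 0 °C
Reagents that add atoms: 3-chloroperoxybenzoic acid, SMILES OOC(=O)c1cccc(Cl)c1
Why: Proposed new method: the peracid should add to the strained bridged carbonyl to give a Criegee adduct, from which the bridgehead carbon C3, tertiary and oxygen-substituted, migrates to oxygen with retention in preference to the CH2 group, so that oxygen enters on the C3 side and gives the acyloxy peroxyketal with both stereocentres unchanged; the closest known reaction type is the Baeyer–Villiger oxidation of 7-oxabicyclo[2.2.1]heptan-2-ones and other alpha-alkoxy bridged ketones, where bridgehead migration is fast enough to leave alkenes untouched, and the fragmentation that an alpha-peroxy ketone could otherwise undergo is disfavoured because the bicycle holds the C3–C(=O) and O2–O1 bonds gauche.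

Step 9
Reactants: 14 rac-(1R,5S)-1-[(6E)-hexadec-6-en-4-yn-1-yl]-2,6,7-trioxabicyclo[3.2.2]nonan-3-one
Product: 15 rac-2-[(3S,6R)-6-[(6E)-hexadec-6-en-4-yn-1-yl]-6-methoxy-1,2-dioxan-3-yl]acetic acid
Conditions: PPTS (10 mol %), MeOH, 0 °C to rt
Reagents that add atoms: methanol, SMILES CO
Why: Acid-catalysed solvolysis of an acyloxy ketal by alkyl–oxygen cleavage (ketal exchange through a peroxycarbenium ion with the tethered carboxylate as leaving group) frees the CH2CO2H arm and places OMe on C3. The exchange is reversible, so C3 should settle as the epimer with axial OMe and equatorial chain, which is the cis relation to the C6 arm required, while C6 is not involved. The weak acid is chosen so that Fischer esterification of the liberated acid does not set in.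

Step 10
Reactants: 15 rac-2-[(3S,6R)-6-[(6E)-hexadec-6-en-4-yn-1-yl]-6-methoxy-1,2-dioxan-3-yl]acetic acid
Product: 16 2-[(3S,6R)-6-[(6E)-hexadec-6-en-4-yn-1-yl]-6-methoxy-1,2-dioxan-3-yl]acetic acid
Conditions: preparative SFC on amylose tris(3,5-dimethylphenylcarbamate)/silica, CO2/MeOH
Reagents that add atoms: none
Why: Resolution of a racemate by chromatography on a chiral stationary phase; no bond is made and no stereocentre changes, and the enantiomer with R at the ketal carbon and S at the CH carbon is collected, its identity to be assigned by chiroptical comparison. Methanol as modifier makes any ketal exchange on the column degenerate.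

## Compound list

1 | undec-1-yne | C#CCCCCCCCCC | starting material
2 | diisobutyl[(E)-undec-1-enyl]alane | CCCCCCCCC/C=C/[Al](CC(C)C)CC(C)C | intermediate (not isolated)
3 | (E)-1-iodoundec-1-ene | CCCCCCCCC/C=C/I | intermediate
4 | pent-4-yn-1-ol | OCCCC#C | starting material
5 | (E)-hexadec-6-en-4-yn-1-ol | CCCCCCCCC/C=C/C#CCCCO | intermediate
6 | (E)-1-iodohexadec-6-en-4-yne | CCCCCCCCC/C=C/C#CCCCI | intermediate
7 | cyclohex-2-en-1-one | O=C1C=CCCC1 | starting material
8 | lithium cyclohexa-1,5-dien-1-olate | [Li]OC1=CCCC=C1 | intermediate (not isolated)
9 | rac-6-[(6E)-hexadec-6-en-4-yn-1-yl]cyclohex-2-en-1-one | CCCCCCCCC/C=C/C#CCCCC1CCC=CC1=O | intermediate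
10 | lithium 2-[(6E)-hexadec-6-en-4-yn-1-yl]cyclohexa-1,5-dien-1-olate | CCCCCCCCC/C=C/C#CCCCC1=C(O[Li])C=CCC1 | intermediate (not isolated)
11 | tert-butyl({2-[(6E)-hexadec-6-en-4-yn-1-yl]cyclohexa-1,5-dien-1-yl}oxy)dimethylsilane (1-alkyl-2-silyloxycyclohexa-1,3-diene) | CCCCCCCCC/C=C/C#CCCCC1=C(O[Si](C)(C)C(C)(C)C)C=CCC1 | intermediate
12 | rac-tert-butyl({(1R,4S)-1-[(6E)-hexadec-6-en-4-yn-1-yl]-2,3-dioxabicyclo[2.2.2]oct-5-en-6-yl}oxy)dimethylsilane | CCCCCCCCC/C=C/C#CCCC[C@@]12CC[C@@H](C=C1O[Si](C)(C)C(C)(C)C)OO2 | intermediate
13 | rac-(1S,4R)-4-[(6E)-hexadec-6-en-4-yn-1-yl]-2,3-dioxabicyclo[2.2.2]octan-5-one | CCCCCCCCC/C=C/C#CCCC[C@@]12CC[C@@H](CC1=O)OO2 | intermediate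
14 | rac-(1R,5S)-1-[(6E)-hexadec-6-en-4-yn-1-yl]-2,6,7-trioxabicyclo[3.2.2]nonan-3-one | CCCCCCCCC/C=C/C#CCCC[C@@]12CC[C@@H](CC(=O)O1)OO2 | intermediate
15 | rac-2-[(3S,6R)-6-[(6E)-hexadec-6-en-4-yn-1-yl]-6-methoxy-1,2-dioxan-3-yl]acetic acid | CCCCCCCCC/C=C/C#CCCC[C@]1(OC)CC[C@@H](CC(=O)O)OO1 | intermediate
16 | 2-[(3S,6R)-6-[(6E)-hexadec-6-en-4-yn-1-yl]-6-methoxy-1,2-dioxan-3-yl]acetic acid | CCCCCCCCC/C=C/C#CCCC[C@]1(OC)CC[C@@H](CC(=O)O)OO1 | target

## Step count and least certain steps

Total: 10 steps. Longest linear sequence: 10 steps, from 1 to 16; 4 enters at step 2 and 7 at step 4.

Step 8 (oxygen insertion). The peracid may be consumed by epoxidation of the enyne alkene before insertion is complete, because a peroxy oxygen donates less to the migrating carbon than an ether oxygen and migration may be slower than in the alpha-alkoxy models. The Criegee adduct may also collapse by cleavage of the O–O bridge, and the acid by-product may ionise the product. The fallback uses only established chemistry and sets out from 9. The potassium dienolate (KN(SiMe3)2, THF, −78 °C) would be hydroxylated with 3-phenyl-2-(phenylsulfonyl)oxaziridine to rac-6-[(6E)-hexadec-6-en-4-yn-1-yl]-6-hydroxycyclohex-2-en-1-one F1. Pb(OAc)4 in MeOH/benzene at 0 °C would cleave the alpha-hydroxy ketone to methyl (2Z,12E)-6-oxodocosa-2,12-dien-10-ynoate F2. Urea–hydrogen peroxide with catalytic Sc(OTf)3 in MeOH would convert the ketone into methyl (2Z,12E)-6-hydroperoxy-6-methoxydocosa-2,12-dien-10-ynoate F3. Et2NH in CF3CH2OH would close the ring by conjugate addition of the hydroperoxide, and brief equilibration with camphorsulfonic acid in MeOH would give methyl rac-2-[(3S,6R)-6-[(6E)-hexadec-6-en-4-yn-1-yl]-6-methoxy-1,2-dioxan-3-yl]acetate F4. LiOH in aqueous THF at 0 °C would then return to the route at 15, which is resolved as in step 10.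

Step 6 (key step). Periselectivity may be lost: attack of singlet oxygen at C3 alone, followed by silyl transfer to the terminal oxygen or by abstraction of an allylic hydrogen, would oxygenate C3 without closing the ring, and the bridged silyl enol ether may decompose on silica. The second hazard is limited by taking crude 12 straight into step 7. The fallback sets out from 9 and replaces the migrating silyl group by an acyl group. LiN(iPr)2 followed by acetic anhydride would give 2-[(6E)-hexadec-6-en-4-yn-1-yl]cyclohexa-1,5-dien-1-yl acetate F5. The same sensitised photooxygenation would give rac-(1R,4S)-1-[(6E)-hexadec-6-en-4-yn-1-yl]-2,3-dioxabicyclo[2.2.2]oct-5-en-6-yl acetate F6. Acid-catalysed transesterification (TsOH cat., MeOH, 0 °C) would release the ketone and return to the route at 13.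

Step 4 (alkylation). Proton exchange between product and unreacted enolate may lead to dialkylation, and the kinetic dienolate may equilibrate or undergo Michael self-condensation at the temperature an unactivated primary iodide needs. The fallback sets out from 7. Condensation with 1,1-dimethylhydrazine would give cyclohex-2-en-1-one N,N-dimethylhydrazone F7. Its alpha-prime lithio derivative (LiN(iPr)2, THF) would be alkylated with 6 to 6-[(6E)-hexadec-6-en-4-yn-1-yl]cyclohex-2-en-1-one N,N-dimethylhydrazone F8. Hydrolysis with CuCl2 in buffered aqueous THF would return to the route at 9.

Step 9 (methanolysis). The liberated acid may be esterified, or the lactone may open by acyl–oxygen cleavage, either of which caps the acid as its methyl ester; with too weak an acid the equilibration at C3 may stay incomplete. The fallback sets out from 14 and uses aprotic Lewis-acid ketal exchange. MeOSiMe3 with catalytic Me3SiOTf in CH2Cl2 at −78 °C would ionise the acyloxy ketal and deliver methoxide axially, the carboxyl leaving as trimethylsilyl rac-2-[(3S,6R)-6-[(6E)-hexadec-6-en-4-yn-1-yl]-6-methoxy-1,2-dioxan-3-yl]acetate F9. Aqueous work-up would hydrolyse the silyl ester and return to the route at 15.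

Step 10 (resolution). The free lipophilic acid may tail or separate poorly on the chiral phase, and material may be lost on scale. The fallback sets out from 15 and relies on crystallisation. Salt formation with one enantiomer of 1-phenylethylamine and fractional crystallisation would give 1-phenylethylammonium 2-[(3S,6R)-6-[(6E)-hexadec-6-en-4-yn-1-yl]-6-methoxy-1,2-dioxan-3-yl]acetate F10. The salt of the wanted acid must be the less soluble one; the amine enantiomer is to be chosen accordingly. Liberation with cold aqueous KHSO4 would return to the route at 16.

Further compounds
F1 | step 8 | rac-6-[(6E)-hexadec-6-en-4-yn-1-yl]-6-hydroxycyclohex-2-en-1-one | CCCCCCCCC/C=C/C#CCCCC1(O)CCC=CC1=O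
F2 | step 8 | methyl (2Z,12E)-6-oxodocosa-2,12-dien-10-ynoate | CCCCCCCCC/C=C/C#CCCCC(=O)CC/C=C\C(=O)OC
F3 | step 8 | methyl (2Z,12E)-6-hydroperoxy-6-methoxydocosa-2,12-dien-10-ynoate (racemic) | CCCCCCCCC/C=C/C#CCCCC(OC)(OO)CC/C=C\C(=O)OC
F4 | step 8 | methyl rac-2-[(3S,6R)-6-[(6E)-hexadec-6-en-4-yn-1-yl]-6-methoxy-1,2-dioxan-3-yl]acetate | CCCCCCCCC/C=C/C#CCCC[C@]1(OC)CC[C@@H](CC(=O)OC)OO1
F5 | step 6 | 2-[(6E)-hexadec-6-en-4-yn-1-yl]cyclohexa-1,5-dien-1-yl acetate | CCCCCCCCC/C=C/C#CCCCC1=C(OC(C)=O)C=CCC1
F6 | step 6 | rac-(1R,4S)-1-[(6E)-hexadec-6-en-4-yn-1-yl]-2,3-dioxabicyclo[2.2.2]oct-5-en-6-yl acetate | CCCCCCCCC/C=C/C#CCCC[C@@]12CC[C@@H](C=C1OC(C)=O)OO2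
F7 | step 4 | cyclohex-2-en-1-one N,N-dimethylhydrazone | CN(C)N=C1C=CCCC1
F8 | step 4 | 6-[(6E)-hexadec-6-en-4-yn-1-yl]cyclohex-2-en-1-one N,N-dimethylhydrazone (racemic) | CCCCCCCCC/C=C/C#CCCCC1CCC=CC1=NN(C)C
F9 | step 9 | trimethylsilyl rac-2-[(3S,6R)-6-[(6E)-hexadec-6-en-4-yn-1-yl]-6-methoxy-1,2-dioxan-3-yl]acetate | CCCCCCCCC/C=C/C#CCCC[C@]1(OC)CC[C@@H](CC(=O)O[Si](C)(C)C)OO1
F10 | step 10 | 1-phenylethylammonium 2-[(3S,6R)-6-[(6E)-hexadec-6-en-4-yn-1-yl]-6-methoxy-1,2-dioxan-3-yl]acetate (cation drawn without its configuration) | CCCCCCCCC/C=C/C#CCCC[C@]1(OC)CC[C@@H](CC(=O)[O-])OO1.CC([NH3+])c1ccccc1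
A1 | alternative 1 | methyl 2-[(3R)-6-methoxy-6-{5-[tri(propan-2-yl)silyl]pent-4-yn-1-yl}-3,6-dihydro-1,2-dioxin-3-yl]acetate (both epimers at the ketal carbon) | CC(C)[Si](C(C)C)(C(C)C)C#CCCCC1(OC)C=C[C@@H](CC(=O)OC)OO1
A2 | alternative 1 | methyl (3R)-3-({3-methoxy-8-[tri(propan-2-yl)silyl]oct-1-en-7-yn-3-yl}peroxy)pent-4-enoate (both epimers at the ketal carbon) | COC(=O)C[C@H](C=C)OOC(OC)(C=C)CCCC#C[Si](C(C)C)(C(C)C)C(C)C
A3 | alternative 2 | tert-butyl(2-{(3S,6R)-6-[(6E)-hexadec-6-en-4-yn-1-yl]-6-methoxy-1,2-dioxan-3-yl}ethoxy)diphenylsilane | CCCCCCCCC/C=C/C#CCCC[C@]1(OC)CC[C@@H](CCO[Si](c2ccccc2)(c2ccccc2)C(C)(C)C)OO1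
A4 | alternative 2 | tert-butyl{[(3S,12E)-3-hydroperoxy-6,6-dimethoxydocos-12-en-10-yn-1-yl]oxy}diphenylsilane | CCCCCCCCC/C=C/C#CCCCC(OC)(OC)CC[C@@H](CCO[Si](c1ccccc1)(c1ccccc1)C(C)(C)C)OO
A5 | alternative 3 | methyl 2-[(3S,6R)-6-methoxy-6-[5-(trimethylsilyl)pent-4-yn-1-yl]-1,2-dioxan-3-yl]acetate | C[Si](C)(C)C#CCCC[C@]1(OC)CC[C@@H](CC(=O)OC)OO1
A6 | alternative 3 | (6-hydroperoxy-6-methoxydec-9-en-1-yn-1-yl)trimethylsilane (racemic) | C[Si](C)(C)C#CCCCC(OC)(OO)CCC=C
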